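**Retrosynthetic overview**

1. Numbering: C1 is the carboxyl carbon, C3–C6 are the ring carbons, C7–C14 the chain. The acid comes from its methyl ester, and the C9=C10 alkene from a Julia–Kocienski reaction of a C1–C9 dioxane aldehyde with a C10–C14 tetrazolyl sulfone.
2. Feature on which the strategy rests: the two peroxide-bearing carbons of the 1,2-dioxane, C3 and C6, are linked on the carbon side only by C4–C5. The ring therefore maps onto a cyclobutene whose C3=C6 double bond has been replaced by oxygen at both ends.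
3. C3–C2 and C6–CH3 are cut back to peroxycarbenium ions, both stored in one 2,3,7-trioxabicyclo[2.2.1]heptane (C3 at acetal level, C6 at ketal level), the ozonide of that cyclobutene.
4. The cyclobutene comes from 3-methylcyclobutanone (C4 fixed by enantioselective enolisation and triflation) and a C7–C9 Grignard reagent from the (S)-hydroxy ester (C8). The sulfone comes from crotonophenone (C12 by Claisen chirality transfer).
5. Ring order: cyclobutene (bought as the cyclobutanone), then trioxolane and 1,2-dioxane closed together in the ozonide, then the ether bridge opened so that only the 1,2-dioxane remains.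

Key step: step 6

Assumption: the sense of the two reagent-controlled steps is taken as (R,R)-amide giving the (S)-enolate in step 4 and D-(−)-tartrate leaving the (R)-carbinol in step 13; if a sense proves opposite, the mirror-image reagent is used.
Assumption: ozonide 12 is written as the diastereomer with the C4 methyl anti to the ether bridge; nothing in the substrate fixes this relation, and material with the bridge on the other face would be carried forward with it, since steps 7 and 9 ionise both bridgeheads.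

**Route**

Step 1
Reactants: 1 methyl (S)-3-hydroxy-2-methylpropanoate
Product: 2 methyl (S)-3-[(tert-butyldiphenylsilyl)oxy]-2-methylpropanoate
Conditions: TBDPSCl, imidazole, DMF, 0 °C → rt
Reagents that add atoms: tert-butyl(chloro)diphenylsilane, CC(C)(C)[Si](Cl)(c1ccccc1)c1ccccc1
Why: Silylation of a primary alcohol; the stereocentre (later C8) is not touched.

Step 2
Reactants: 2 methyl (S)-3-[(tert-butyldiphenylsilyl)oxy]-2-methylpropanoate
Product: 3 (R)-3-[(tert-butyldiphenylsilyl)oxy]-2-methylpropan-1-ol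
Conditions: i-Bu2AlH (2.5 equiv), CH2Cl2, −78 → 0 °C; potassium sodium tartrate (aq)
Reagents that add atoms: none
Why: Hydride reduction of the ester to the primary alcohol without enolisation (the descriptor changes by priority only).

Step 3
Reactants: 3 (R)-3-[(tert-butyldiphenylsilyl)oxy]-2-methylpropan-1-ol
Product: 4 (S)-(3-bromo-2-methylpropoxy)(tert-butyl)diphenylsilane
Conditions: CBr4, PPh3, CH2Cl2, 0 °C
Reagents that add atoms: carbon tetrabromide, BrC(Br)(Br)Br
Why: Appel bromination of a primary alcohol under neutral conditions that leave the silyl ether intact.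

Step 4
Reactants: 5 3-methylcyclobutan-1-one
Product: 7 (S)-3-methylcyclobut-1-en-1-yl trifluoromethanesulfonate, via lithium enolate 6 (not isolated)
Conditions: (R,R)-bis(1-phenylethyl)amine, n-BuLi, LiCl, THF, −100 °C; then Comins' reagent, −78 → −20 °C
Reagents that add atoms: N-(5-chloropyridin-2-yl)-1,1,1-trifluoro-N-[(trifluoromethyl)sulfonyl]methanesulfonamide (Comins' reagent), O=S(=O)(N(c1ccc(Cl)cn1)S(=O)(=O)C(F)(F)F)C(F)(F)F
Why: Enantioselective deprotonation of a prochiral 3-substituted cyclobutanone by a chiral lithium amide removes one of the two enantiotopic α-methylene protons, so the ring carbon bearing methyl (later C4) becomes a stereocentre of (S) configuration, and O-triflation of the enolate preserves it.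

Step 5
Reactants: 4 (S)-(3-bromo-2-methylpropoxy)(tert-butyl)diphenylsilane; 7 (S)-3-methylcyclobut-1-en-1-yl trifluoromethanesulfonate
Product: 9 tert-butyl{(2R)-2-methyl-3-[(3S)-3-methylcyclobut-1-en-1-yl]propoxy}diphenylsilane, via Grignard reagent 8 (not isolated)
Conditions: Mg, THF, 40 °C; then 7, Fe(acac)3 (5 mol%), THF/NMP, −30 → 0 °C
Reagents that add atoms: none
Why: Fe(acac)3-catalysed cross-coupling of an alkyl Grignard reagent with an alkenyl triflate forms C6–C7 at low temperature without touching either stereocentre.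

Step 6
Reactants: 9 tert-butyl{(2R)-2-methyl-3-[(3S)-3-methylcyclobut-1-en-1-yl]propoxy}diphenylsilane
Product: 12 (1R,4S,5S)-1-[(2R)-3-[(tert-butyldiphenylsilyl)oxy]-2-methylpropyl]-5-methyl-2,3,7-trioxabicyclo[2.2.1]heptane, via primary ozonide 10 (not isolated), via carbonyl oxide 11 (not isolated)
Conditions: O3 (1.05 equiv), pentane/CH2Cl2 (5:1, 0.02 M), −78 °C; N2 purge; no reductant; concentrated below 20 °C
Reagents that add atoms: ozone, [O-][O+]=O
Why: 1,3-Dipolar cycloaddition of ozone to the strained C3=C6 bond gives primary ozonide 10, which cycloreverts to a carbonyl oxide and a carbonyl that stay joined by C4–C5 (drawn as 11; the opposite split converges), and these recombine by intramolecular 1,3-dipolar cycloaddition, the Criegee sequence known to turn cyclobutenes into isolable 2,3,7-trioxabicyclo[2.2.1]heptanes. That single [3+2] closure forms the 1,2,4-trioxolane, and because dipole and dipolarophile are tethered it closes at the same time the 1,2-dioxane (C3–O–O–C6–C5–C4) and the oxolane (C3–O–C6–C5–C4), making the two peroxide bonds C3–O and C6–O and the C3–O–C6 ether bridge. The new stereocentres C3 and C6 are bridgeheads whose mutual configuration is dictated by the bicycle; their relation to the C4 methyl (drawn in 12 with the methyl anti to the ether bridge) is not controlled by anything in the substrate and need not be, because both carbons are ionised again in steps 7 and 9. C4 and C8 are not touched. The step needs ozone to attack only the cyclobutene, which the absence of any other alkene and the far slower ozonation of the silyl phenyl rings secure when one equivalent is dosed, and it needs ring closure to beat oligomeric peroxide formation, which the two-carbon tether, the non-participating solvent, dilution and −78 °C favour.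

Step 7
Reactants: 12 (1R,4S,5S)-1-[(2R)-3-[(tert-butyldiphenylsilyl)oxy]-2-methylpropyl]-5-methyl-2,3,7-trioxabicyclo[2.2.1]heptane
Product: 14 (4S,6R)-6-[(2R)-3-[(tert-butyldiphenylsilyl)oxy]-2-methylpropyl]-4,6-dimethyl-1,2-dioxan-3-ol, via silyl peroxyacetal 13 (not isolated)
Conditions: Me3Al (3 equiv), TMSOTf (1.1 equiv), CH2Cl2, −78 → −50 °C; potassium sodium tartrate (aq); then citric acid, THF/H2O, 0 °C
Reagents that add atoms: trimethylaluminium, C[Al](C)C
Why: Proposed new method: TMSOTf should silylate the ether bridge oxygen (the only oxygen outside the peroxide), and heterolysis of its bond to the fully substituted C6 should give the tertiary peroxycarbenium ion while C3 stays as a silyl peroxyacetal; Me3Al should then transfer methyl along the axial trajectory of the half-chair in which the C4 methyl is pseudo-equatorial, so the new methyl is trans to the C4 methyl (6R) on whichever face the bridge oxygen stood, because that oxygen leaves as a silyl ether that cannot deliver methyl itself; the closest known reaction types are Lewis-acid ionisation of 1,2,4-trioxolanes to peroxycarbenium ions trapped by allylsilanes and axial methylation by Me3Al of cyclic oxocarbenium ions made from ketals, anomeric sulfones or fluorides, and dialkyl peroxides are known to survive Me3Al at −78 °C; mild acid then hydrolyses the C3 silyl ether to the peroxy hemiacetal (C3 anomers).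

Step 8
Reactants: 14 (4S,6R)-6-[(2R)-3-[(tert-butyldiphenylsilyl)oxy]-2-methylpropyl]-4,6-dimethyl-1,2-dioxan-3-ol
Product: 15 (4S,6R)-6-[(2R)-3-[(tert-butyldiphenylsilyl)oxy]-2-methylpropyl]-4,6-dimethyl-1,2-dioxan-3-yl acetate
Conditions: Ac2O, pyridine, DMAP (cat.), CH2Cl2, 0 °C
Reagents that add atoms: acetic anhydride, CC(=O)OC(C)=O
Why: Acylation of the cyclic peroxy hemiacetal hydroxyl with a weak base at 0 °C turns C3–OH into a leaving group; the C3 configuration is irrelevant because it is ionised next.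

Step 9
Reactants: 15 (4S,6R)-6-[(2R)-3-[(tert-butyldiphenylsilyl)oxy]-2-methylpropyl]-4,6-dimethyl-1,2-dioxan-3-yl acetate; 16 tert-butyl[(1-methoxyethenyl)oxy]dimethylsilane
Product: 17 methyl 2-[(3S,4S,6R)-6-[(2R)-3-[(tert-butyldiphenylsilyl)oxy]-2-methylpropyl]-4,6-dimethyl-1,2-dioxan-3-yl]acetate
Conditions: TMSOTf (0.2 equiv), CH2Cl2, −78 °C
Reagents that add atoms: none
Why: Lewis-acid ionisation of the peroxyacetal acetate gives the C3 peroxycarbenium ion, which the ketene silyl acetal attacks (Mukaiyama-type substitution known for cyclic peroxyacetals) axially on the half-chair that keeps the C4 methyl and the C6 side chain pseudo-equatorial (the other half-chair has a syn-diaxial methyl/alkyl clash), placing C2 cis to the C4 methyl (3S).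

Step 10
Reactants: 17 methyl 2-[(3S,4S,6R)-6-[(2R)-3-[(tert-butyldiphenylsilyl)oxy]-2-methylpropyl]-4,6-dimethyl-1,2-dioxan-3-yl]acetate
Product: 18 methyl 2-[(3S,4S,6R)-6-[(2R)-3-hydroxy-2-methylpropyl]-4,6-dimethyl-1,2-dioxan-3-yl]acetate
Conditions: HF·pyridine, pyridine/THF, 0 °C → rt
Reagents that add atoms: none
Why: Buffered fluoride cleaves the primary silyl ether without the basicity that could open the dioxane by β-elimination from the ester.

Step 11
Reactants: 18 methyl 2-[(3S,4S,6R)-6-[(2R)-3-hydroxy-2-methylpropyl]-4,6-dimethyl-1,2-dioxan-3-yl]acetate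
Product: 19 methyl 2-[(3S,4S,6S)-4,6-dimethyl-6-[(2R)-2-methyl-3-oxopropyl]-1,2-dioxan-3-yl]acetate (C6 reads S only because the formyl group changes the priorities)
Conditions: Dess–Martin periodinane, NaHCO3, CH2Cl2, 0 °C → rt
Reagents that add atoms: none
Why: Buffered Dess–Martin oxidation gives the α-branched aldehyde without epimerising C8 and is compatible with the peroxide; the aldehyde is used at once.

Step 12
Reactants: 20 (E)-1-phenylbut-2-en-1-one
Product: 21 rac-(E)-1-phenylbut-2-en-1-ol
Conditions: NaBH4, CeCl3·7H2O, MeOH, 0 °C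
Reagents that add atoms: none
Why: Luche reduction gives clean 1,2-reduction of the enone to the racemic allylic alcohol.

Step 13
Reactants: 21 rac-(E)-1-phenylbut-2-en-1-ol
Product: 22 (R,E)-1-phenylbut-2-en-1-ol
Conditions: Ti(OiPr)4 (0.1 equiv), D-(−)-diisopropyl tartrate (0.15 equiv), t-BuOOH (0.6 equiv), 4 Å MS, CH2Cl2, −20 °C
Reagents that add atoms: none
Why: Sharpless kinetic resolution epoxidises the (S)-carbinol faster with the D-tartrate, so the (R)-alcohol should be recovered in high enantiomeric purity past half conversion.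

Step 14
Reactants: 22 (R,E)-1-phenylbut-2-en-1-ol
Product: 25 ethyl (3S,4E)-3-methyl-5-phenylpent-4-enoate, via mixed orthoester 23 (not isolated), via ketene acetal 24 (not isolated)
Conditions: MeC(OEt)3, EtCO2H (cat.), 135 °C, EtOH distilled off
Reagents that add atoms: triethyl orthoacetate, CC(OCC)(OCC)OCC
Why: Johnson–Claisen rearrangement through a chair transition state with phenyl equatorial transfers the (R)-carbinol configuration to C12 (S) and forms the E-styrene C13=C14.

Step 15
Reactants: 25 ethyl (3S,4E)-3-methyl-5-phenylpent-4-enoate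
Product: 26 (3S,4E)-3-methyl-5-phenylpent-4-en-1-ol
Conditions: LiAlH4, Et2O, 0 °C
Reagents that add atoms: none
Why: Hydride reduction of the ester to the primary alcohol leaves the styrene, which is not conjugated to the carbonyl, and C12 untouched.

Step 16
Reactants: 26 (3S,4E)-3-methyl-5-phenylpent-4-en-1-ol
Product: 27 5-{[(3S,4E)-3-methyl-5-phenylpent-4-en-1-yl]sulfanyl}-1-phenyl-1H-tetrazole
Conditions: 1-phenyl-1H-tetrazole-5-thiol, PPh3, DIAD, THF, 0 °C → rt
Reagents that add atoms: 1-phenyl-1H-tetrazole-5-thiol, Sc1nnnn1-c1ccccc1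
Why: Mitsunobu thioetherification of a primary alcohol with the acidic tetrazole thiol.

Step 17
Reactants: 27 5-{[(3S,4E)-3-methyl-5-phenylpent-4-en-1-yl]sulfanyl}-1-phenyl-1H-tetrazole
Product: 28 5-{[(3S,4E)-3-methyl-5-phenylpent-4-en-1-yl]sulfonyl}-1-phenyl-1H-tetrazole
Conditions: (NH4)6Mo7O24·4H2O (cat.), H2O2 (30% aq), EtOH, 0 °C → rt
Reagents that add atoms: hydrogen peroxide, OO
Why: Oxidation with H2O2 catalysed by (NH4)6Mo7O24 converts sulfide into sulfone chemoselectively in the presence of the disubstituted styrene.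

Step 18
Reactants: 28 5-{[(3S,4E)-3-methyl-5-phenylpent-4-en-1-yl]sulfonyl}-1-phenyl-1H-tetrazole; 19 methyl 2-[(3S,4S,6S)-4,6-dimethyl-6-[(2R)-2-methyl-3-oxopropyl]-1,2-dioxan-3-yl]acetate
Product: 30 methyl 2-[(3S,4S,6R)-6-[(2R,3E,6S,7E)-2,6-dimethyl-8-phenylocta-3,7-dien-1-yl]-4,6-dimethyl-1,2-dioxan-3-yl]acetate, via metalated sulfone 29 (not isolated)
Conditions: KHMDS, DME, −78 °C, 20 min; then 19, −78 °C → rt
Reagents that add atoms: none
Why: Julia–Kocienski olefination of the pre-metalated phenyltetrazolyl sulfone with an α-branched aldehyde gives the E alkene C9=C10, and the sulfonyl carbanion is too weak a base to enolise the ester.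

Step 19
Reactants: 30 methyl 2-[(3S,4S,6R)-6-[(2R,3E,6S,7E)-2,6-dimethyl-8-phenylocta-3,7-dien-1-yl]-4,6-dimethyl-1,2-dioxan-3-yl]acetate
Product: 31 2-[(3S,4S,6R)-6-[(2R,3E,6S,7E)-2,6-dimethyl-8-phenylocta-3,7-dien-1-yl]-4,6-dimethyl-1,2-dioxan-3-yl]acetic acid (CNP0179089.2)
Conditions: LiOH·H2O, THF/MeOH/H2O, 0 °C → rt; then 1 M HCl to pH 3–4
Reagents that add atoms: lithium hydroxide, [Li+].[OH-]
Why: Saponification of the methyl ester by acyl substitution at 0 °C, where hydroxide attack at the carbonyl should outrun enolate-driven opening of the peroxide ring.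

**Compound list**

1 | methyl (S)-3-hydroxy-2-methylpropanoate | C[C@@H](CO)C(=O)OC | starting material
2 | methyl (S)-3-[(tert-butyldiphenylsilyl)oxy]-2-methylpropanoate | COC(=O)[C@@H](C)CO[Si](c1ccccc1)(c1ccccc1)C(C)(C)C | intermediate
3 | (R)-3-[(tert-butyldiphenylsilyl)oxy]-2-methylpropan-1-ol | OC[C@@H](C)CO[Si](c1ccccc1)(c1ccccc1)C(C)(C)C | intermediate
4 | (S)-(3-bromo-2-methylpropoxy)(tert-butyl)diphenylsilane | BrC[C@@H](C)CO[Si](c1ccccc1)(c1ccccc1)C(C)(C)C | intermediate
5 | 3-methylcyclobutan-1-one | CC1CC(=O)C1 | starting material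
6 | lithium (S)-3-methylcyclobut-1-en-1-olate | [Li+].[O-]C1=C[C@@H](C)C1 | intermediate (not isolated)
7 | (S)-3-methylcyclobut-1-en-1-yl trifluoromethanesulfonate | O=S(=O)(OC1=C[C@@H](C)C1)C(F)(F)F | intermediate
8 | {(S)-3-[(tert-butyldiphenylsilyl)oxy]-2-methylpropyl}magnesium bromide | Br[Mg]C[C@@H](C)CO[Si](c1ccccc1)(c1ccccc1)C(C)(C)C | intermediate (not isolated)
9 | tert-butyl{(2R)-2-methyl-3-[(3S)-3-methylcyclobut-1-en-1-yl]propoxy}diphenylsilane | CC(C)(C)[Si](c1ccccc1)(c1ccccc1)OC[C@H](C)CC1=C[C@@H](C)C1 | intermediate (key-step precursor)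
10 | 1-[(2R)-3-[(tert-butyldiphenylsilyl)oxy]-2-methylpropyl]-6-methyl-2,3,4-trioxabicyclo[3.2.0]heptane (primary ozonide, trioxolane anti to the ring methyl) | CC(C)(C)[Si](c1ccccc1)(c1ccccc1)OC[C@H](C)C[C@]12C[C@H](C)[C@H]1OOO2 | intermediate (not isolated)
11 | (2S,6R)-7-[(tert-butyldiphenylsilyl)oxy]-2,6-dimethyl-4-oxoheptanal O-oxide (carbonyl oxide at C3, ketone at C6) | CC(C)(C)[Si](c1ccccc1)(c1ccccc1)OC[C@H](C)CC(=O)C[C@H](C)C=[O+][O-] | intermediate (not isolated)
12 | (1R,4S,5S)-1-[(2R)-3-[(tert-butyldiphenylsilyl)oxy]-2-methylpropyl]-5-methyl-2,3,7-trioxabicyclo[2.2.1]heptane (methyl anti to the ether bridge) | CC(C)(C)[Si](c1ccccc1)(c1ccccc1)OC[C@H](C)C[C@@]12C[C@H](C)[C@@H](O1)OO2 | intermediate (key-step product)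
13 | {[(4S,6R)-6-[(2R)-3-[(tert-butyldiphenylsilyl)oxy]-2-methylpropyl]-4,6-dimethyl-1,2-dioxan-3-yl]oxy}trimethylsilane (C3 epimers) | CC(C)(C)[Si](c1ccccc1)(c1ccccc1)OC[C@H](C)C[C@]1(C)C[C@H](C)C(O[Si](C)(C)C)OO1 | intermediate (not isolated)
14 | (4S,6R)-6-[(2R)-3-[(tert-butyldiphenylsilyl)oxy]-2-methylpropyl]-4,6-dimethyl-1,2-dioxan-3-ol (C3 anomers) | CC(C)(C)[Si](c1ccccc1)(c1ccccc1)OC[C@H](C)C[C@]1(C)C[C@H](C)C(O)OO1 | intermediate
15 | (4S,6R)-6-[(2R)-3-[(tert-butyldiphenylsilyl)oxy]-2-methylpropyl]-4,6-dimethyl-1,2-dioxan-3-yl acetate (C3 anomers) | CC(C)(C)[Si](c1ccccc1)(c1ccccc1)OC[C@H](C)C[C@]1(C)C[C@H](C)C(OC(C)=O)OO1 | intermediate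
16 | tert-butyl[(1-methoxyethenyl)oxy]dimethylsilane | C=C(OC)O[Si](C)(C)C(C)(C)C | starting material
17 | methyl 2-[(3S,4S,6R)-6-[(2R)-3-[(tert-butyldiphenylsilyl)oxy]-2-methylpropyl]-4,6-dimethyl-1,2-dioxan-3-yl]acetate | CC(C)(C)[Si](c1ccccc1)(c1ccccc1)OC[C@H](C)C[C@]1(C)C[C@H](C)[C@H](CC(=O)OC)OO1 | intermediate
18 | methyl 2-[(3S,4S,6R)-6-[(2R)-3-hydroxy-2-methylpropyl]-4,6-dimethyl-1,2-dioxan-3-yl]acetate | OC[C@H](C)C[C@]1(C)C[C@H](C)[C@H](CC(=O)OC)OO1 | intermediate
19 | methyl 2-[(3S,4S,6S)-4,6-dimethyl-6-[(2R)-2-methyl-3-oxopropyl]-1,2-dioxan-3-yl]acetate | O=C[C@H](C)C[C@]1(C)C[C@H](C)[C@H](CC(=O)OC)OO1 | intermediate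
20 | (E)-1-phenylbut-2-en-1-one | C/C=C/C(=O)c1ccccc1 | starting material
21 | rac-(E)-1-phenylbut-2-en-1-ol | C/C=C/C(O)c1ccccc1 | intermediate
22 | (R,E)-1-phenylbut-2-en-1-ol | C/C=C/[C@@H](O)c1ccccc1 | intermediate
23 | {(1R,2E)-1-[(1,1-diethoxyethyl)oxy]but-2-en-1-yl}benzene | C/C=C/[C@@H](OC(C)(OCC)OCC)c1ccccc1 | intermediate (not isolated)
24 | {(1R,2E)-1-[(1-ethoxyethenyl)oxy]but-2-en-1-yl}benzene | C/C=C/[C@@H](OC(=C)OCC)c1ccccc1 | intermediate (not isolated)
25 | ethyl (3S,4E)-3-methyl-5-phenylpent-4-enoate | CCOC(=O)C[C@H](C)/C=C/c1ccccc1 | intermediate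
26 | (3S,4E)-3-methyl-5-phenylpent-4-en-1-ol | OCC[C@H](C)/C=C/c1ccccc1 | intermediate
27 | 5-{[(3S,4E)-3-methyl-5-phenylpent-4-en-1-yl]sulfanyl}-1-phenyl-1H-tetrazole | c1ccccc1-n1nnnc1SCC[C@H](C)/C=C/c1ccccc1 | intermediate
28 | 5-{[(3S,4E)-3-methyl-5-phenylpent-4-en-1-yl]sulfonyl}-1-phenyl-1H-tetrazole | c1ccccc1-n1nnnc1S(=O)(=O)CC[C@H](C)/C=C/c1ccccc1 | intermediate
29 | potassium salt of the α-sulfonyl carbanion of 28 | [K+].c1ccccc1-n1nnnc1S(=O)(=O)[CH-]C[C@H](C)/C=C/c1ccccc1 | intermediate (not isolated)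
30 | methyl 2-[(3S,4S,6R)-6-[(2R,3E,6S,7E)-2,6-dimethyl-8-phenylocta-3,7-dien-1-yl]-4,6-dimethyl-1,2-dioxan-3-yl]acetate | C[C@H](/C=C/c1ccccc1)C/C=C/[C@H](C)C[C@]1(C)C[C@H](C)[C@H](CC(=O)OC)OO1 | intermediate
31 | 2-[(3S,4S,6R)-6-[(2R,3E,6S,7E)-2,6-dimethyl-8-phenylocta-3,7-dien-1-yl]-4,6-dimethyl-1,2-dioxan-3-yl]acetic acid | C[C@H](/C=C/c1ccccc1)C/C=C/[C@H](C)C[C@]1(C)C[C@H](C)[C@H](CC(=O)O)OO1 | target

**Step count**

Total: 19 steps. Longest linear sequence: 12 steps (1, 2, 3, 5, 6, 7, 8, 9, 10, 11, 18, 19, from the hydroxy ester 1).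

**Steps most likely to fail**

Step 7 (the proposed methyl transfer). The Lewis acid may break the O–O bond instead of the C6–O bridge bond (Hock-type fragmentation), methyl may be transferred to peroxide oxygen, the silyl acetal at C3 may ionise a second time, or methyl may be delivered within an ion pair so that facial control by C4 is lost. The fallback uses known chemistry only and gives up stereocontrol at C6. It sets out from ozonide 12 and returns at 17. PPh3 in CH2Cl2 reduces the ozonide to the keto aldehyde F1. Ph3P=CHCO2Me in CH2Cl2 at rt homologates the aldehyde alone to the keto enoate F2. Ph3P=CH2 (from Ph3PCH3Br and KOt-Bu, THF, 0 °C) converts the ketone into the 1,1-disubstituted alkene F3. Mukaiyama–Isayama hydroperoxysilylation (Co(acac)2 cat., O2, Et3SiH, ClCH2CH2Cl) adds the peroxide at the tertiary carbon of the electron-rich alkene in preference to the enoate, giving the silyl peroxide F4 as both C6 epimers. HCl (cat.) in MeOH frees the hydroperoxide F5, and Et2NH in CF3CH2OH closes the 1,2-dioxane by 6-exo peroxy-Michael addition. Compound 17 is separated from its C6 and C3 diastereomers by chromatography.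

Step 6 (the key ozonolysis). The carbonyl oxide may add to a carbonyl of another molecule and give oligomeric peroxides, the ozonide may be lost on concentration, or excess ozone may attack the phenyl rings. The fallback replaces the recombination by solvent capture; it sets out from cyclobutene 9 and returns at 17. Ozonolysis in CH2Cl2/MeOH at −78 °C lets methanol trap the carbonyl oxide, and the resulting hydroperoxide closes onto the neighbouring carbonyl to the cyclic methoxy peroxy hemiketal F6 (the other regiochemistry of capture converges in the next operation). TsOH (cat.) in MeOH gives the 3,6-dimethoxy-1,2-dioxane F7. Me3Al/TMSOTf in CH2Cl2 at −78 °C ionises the tertiary ketal carbon C6 and delivers methyl under the same C4 control as in step 7, here on a peroxyketal, giving the 3-methoxy-6-methyl dioxane F8. F8 reacts with 16 and TiCl4 in CH2Cl2 at −78 °C (known substitution of 3-alkoxy-1,2-dioxanes by ketene silyl acetals) to give 17.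

Step 4 (enantioselective enolisation). Discrimination between the two enantiotopic α-methylene groups may be incomplete for a substituent as small as methyl, proton exchange between enolate and ketone may erode it further, and the volatile triflate may be lost on isolation. The fallback drops reagent control and uses the C8 centre for separation; it sets out from ketone 5 and returns at 9. LDA in THF at −78 °C followed by Comins' reagent gives the racemic triflate, that is 7 with its enantiomer F9. Coupling with Grignard reagent 8 as in step 5 gives 9 together with its C4 epimer F10. The two diastereomers are separated by preparative chromatography on a chiral stationary phase, and 9 is carried on.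

**Further compounds**

F1 | step 7 | (2S,6R)-7-[(tert-butyldiphenylsilyl)oxy]-2,6-dimethyl-4-oxoheptanal | O=C[C@@H](C)CC(=O)C[C@@H](C)CO[Si](c1ccccc1)(c1ccccc1)C(C)(C)C
F2 | step 7 | methyl (2E,4S,8R)-9-[(tert-butyldiphenylsilyl)oxy]-4,8-dimethyl-6-oxonon-2-enoate | COC(=O)/C=C/[C@@H](C)CC(=O)C[C@@H](C)CO[Si](c1ccccc1)(c1ccccc1)C(C)(C)C
F3 | step 7 | methyl (2E,4S,8R)-9-[(tert-butyldiphenylsilyl)oxy]-4,8-dimethyl-6-methylidenenon-2-enoate | COC(=O)/C=C/[C@@H](C)CC(=C)C[C@@H](C)CO[Si](c1ccccc1)(c1ccccc1)C(C)(C)C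
F4 | step 7 | methyl (2E,4S,8R)-9-[(tert-butyldiphenylsilyl)oxy]-4,6,8-trimethyl-6-[(triethylsilyl)peroxy]non-2-enoate (both C6 epimers) | COC(=O)/C=C/[C@@H](C)CC(C)(OO[Si](CC)(CC)CC)C[C@@H](C)CO[Si](c1ccccc1)(c1ccccc1)C(C)(C)C
F5 | step 7 | methyl (2E,4S,8R)-9-[(tert-butyldiphenylsilyl)oxy]-6-hydroperoxy-4,6,8-trimethylnon-2-enoate (both C6 epimers) | COC(=O)/C=C/[C@@H](C)CC(C)(OO)C[C@@H](C)CO[Si](c1ccccc1)(c1ccccc1)C(C)(C)C
F6 | step 6 | (5S)-3-[(2R)-3-[(tert-butyldiphenylsilyl)oxy]-2-methylpropyl]-6-methoxy-5-methyl-1,2-dioxan-3-ol | CC(C)(C)[Si](c1ccccc1)(c1ccccc1)OC[C@H](C)CC1(O)C[C@H](C)C(OC)OO1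
F7 | step 6 | (5S)-3-[(2R)-3-[(tert-butyldiphenylsilyl)oxy]-2-methylpropyl]-3,6-dimethoxy-5-methyl-1,2-dioxane | CC(C)(C)[Si](c1ccccc1)(c1ccccc1)OC[C@H](C)CC1(OC)C[C@H](C)C(OC)OO1
F8 | step 6 | (3R,5S)-3-[(2R)-3-[(tert-butyldiphenylsilyl)oxy]-2-methylpropyl]-6-methoxy-3,5-dimethyl-1,2-dioxane | CC(C)(C)[Si](c1ccccc1)(c1ccccc1)OC[C@H](C)C[C@]1(C)C[C@H](C)C(OC)OO1
F9 | step 4 | (R)-3-methylcyclobut-1-en-1-yl trifluoromethanesulfonate | O=S(=O)(OC1=C[C@H](C)C1)C(F)(F)F
F10 | step 4 | tert-butyl{(2R)-2-methyl-3-[(3R)-3-methylcyclobut-1-en-1-yl]propoxy}diphenylsilane | CC(C)(C)[Si](c1ccccc1)(c1ccccc1)OC[C@H](C)CC1=C[C@H](C)C1
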